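**Retrosynthetic overview**
- Calycopterin is traced back, through O-debenzylation and methylation of the free 8-hydroxyl, to 4'-benzyloxy-5,8-dihydroxy-3,6,7-trimethoxyflavone.
- The strategy rests on ring A (C4a, C5, C6, C7, C8, C8a). Its contiguous oxygen-bearing carbons C5(OH)–C6(OMe)–C7(OMe)–C8(O) are the four carbons of dimethyl squarate, and the C4a=C8a edge is the C5=C6 double bond of a 2-aryl-3-methoxy-4-pyranone. Ring A is therefore cut at C4a–C5 (organometallic addition) and at C8–C8a (thermal ring expansion of a 4-hydroxycyclobutenone).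
- The pyranone (ring C) comes from oxidative ring expansion of an aryl furyl carbinol, made from furfural and 1-(benzyloxy)-4-bromobenzene; the oxygen shift to the 3-hydroxy-4-pyranone goes through an epoxy ketone.
- Ring order: B is bought, C is made from the furan, A is closed last by benzannulation.

Key step: step 9

Remark: compounds 5, 6 and 7 are carried as mixtures of racemic diastereomers, because step 5 removes every one of their stereocentres. Hydroquinone 16 is assumed to be handled under argon and methylated without storage.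

**Step 1**
Reactants: 1 furfural; 2 1-(benzyloxy)-4-bromobenzene
Product: 4 [4-(benzyloxy)phenyl](furan-2-yl)methanol (racemic), via 4-(benzyloxy)phenylmagnesium bromide 3 (not isolated)
Conditions: Mg turnings, I2 (cat.), THF, reflux; then 1, THF, 0 °C to rt; aq. NH4Cl
Reagents that add atoms: none
Why: Grignard formation from the aryl bromide and 1,2-addition to the non-enolisable aldehyde is routine; the carbinol centre forms without control (racemic), which does not matter because it later becomes an sp2 ring carbon.

**Step 2**
Reactants: 4 [4-(benzyloxy)phenyl](furan-2-yl)methanol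
Product: 5 2-[4-(benzyloxy)phenyl]-6-hydroxy-2H-pyran-3(6H)-one (racemic, mixture of C6 anomers)
Conditions: N-bromosuccinimide, NaHCO3, THF/H2O (4:1), 0 °C
Reagents that add atoms: water, O
Why: Achmatowicz rearrangement, in which the furan (far more nucleophilic than the benzyloxyphenyl ring) is oxidised to the cis-ene-dione and the carbinol oxygen closes onto the aldehyde as a cyclic hemiacetal; the anomeric centre forms as a mixture, which is acceptable.

**Step 3**
Reactants: 5 2-[4-(benzyloxy)phenyl]-6-hydroxy-2H-pyran-3(6H)-one
Product: 6 2-[4-(benzyloxy)phenyl]-6-methoxy-2H-pyran-3(6H)-one (racemic, mixture of anomers)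
Conditions: HC(OMe)3, BF3·OEt2 (cat.), CH2Cl2, 0 °C
Reagents that add atoms: trimethyl orthoformate, COC(OC)OC
Why: Lewis-acid-catalysed acetal exchange (O-glycosidation through the ring oxocarbenium ion) caps the hemiacetal so the enone survives the basic epoxidation; the anomeric configuration is uncontrolled and irrelevant.

**Step 4**
Reactants: 6 2-[4-(benzyloxy)phenyl]-6-methoxy-2H-pyran-3(6H)-one
Product: 7 4-[4-(benzyloxy)phenyl]-2-methoxy-3,7-dioxabicyclo[4.1.0]heptan-5-one (the 4,5-epoxide of 6; racemic, mixture of diastereomers)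
Conditions: 30% aq. H2O2, NaOH (0.2 equiv), MeOH, 0 °C
Reagents that add atoms: hydrogen peroxide, OO
Why: Weitz–Scheffer nucleophilic epoxidation of the enone (conjugate addition of hydroperoxide, then closure on oxygen) places the oxygen on C4 that becomes the pyranone carbonyl; attack anti to the 6-methoxy group is expected, but every stereoisomer converges in step 5.

**Step 5**
Reactants: 7 the epoxy ketone
Product: 8 2-[4-(benzyloxy)phenyl]-3-hydroxy-4H-pyran-4-one
Conditions: 2 M aq. H2SO4, 1,4-dioxane, 90 °C
Reagents that add atoms: none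
Why: acid-catalysed isomerisation of the α,β-epoxy ketone to the diosphenol (the C5–O bond breaks, oxygen stays on C4), tautomerisation into conjugation with the aryl group and β-elimination of methanol from C6 should give the 3-hydroxy-4-pyranone, as in the maltol-type rearrangement; all stereocentres disappear and the benzyl aryl ether tolerates dilute acid.

**Step 6**
Reactants: 8 2-[4-(benzyloxy)phenyl]-3-hydroxy-4H-pyran-4-one
Product: 9 2-[4-(benzyloxy)phenyl]-3-methoxy-4H-pyran-4-one
Conditions: MeI, K2CO3, acetone, reflux
Reagents that add atoms: iodomethane, CI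
Why: Williamson O-alkylation of the acidic enolic 3-hydroxyl, the only acidic site, installs the future 3-OMe of the flavone.

**Step 7**
Reactants: 9 2-[4-(benzyloxy)phenyl]-3-methoxy-4H-pyran-4-one
Product: 10 2-[4-(benzyloxy)phenyl]-5-iodo-3-methoxy-4H-pyran-4-one
Conditions: I2 (0.6 equiv), (NH4)2Ce(NO3)6 (1.1 equiv), MeCN, 60 °C
Reagents that add atoms: iodine, II
Why: electrophilic iodination by oxidatively generated iodonium should occur at C5, which is the β-carbon of the O1–C6=C5 enol ether and the α-carbon of the enone and the only nucleophilic ring CH, while the aryl ring is deactivated by conjugation with pyranone C2.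

**Step 8**
Reactants: 10 2-[4-(benzyloxy)phenyl]-5-iodo-3-methoxy-4H-pyran-4-one; 11 dimethyl squarate
Product: 13 4-{6-[4-(benzyloxy)phenyl]-5-methoxy-4-oxo-4H-pyran-3-yl}-4-hydroxy-2,3-dimethoxycyclobut-2-en-1-one (racemic), via pyranon-5-ylmagnesium chloride 12 (not isolated)
Conditions: i-PrMgCl·LiCl, THF, −40 °C; cannulate into 11 (1.3 equiv), THF, −78 °C; aq. NH4Cl at −78 °C
Reagents that add atoms: none
Why: iodine–magnesium exchange on the electron-poor α-iodo vinylogous ester is fast at low temperature and gives an alkenylmagnesium held by chelation to the C4 carbonyl, and inverse addition to excess squarate gives 1,2-addition at one of the two equivalent ketone carbonyls, forming the C4a–C5 bond; the carbinol centre is racemic and is consumed in step 9.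

**Step 9**
Reactants: 13 the 4-hydroxy-4-(pyranonyl)cyclobutenone
Product: 16 4'-benzyloxy-5,8-dihydroxy-3,6,7-trimethoxyflavone, via (Z)-dienylketene 14 (not isolated), via 8aH-cyclohexadienone 15 (not isolated)
Conditions: degassed toluene, 110 °C, Ar
Reagents that add atoms: none
Why: Heating opens the cyclobutenone by conrotatory 4π electrocyclic cleavage of the C1–C4 bond, the donor hydroxyl rotating outward so that the pyranonyl group lies cis to the ketene in 14. The triene made up of the ketene C=C, the C(OMe)=C(OH) bond and the pyranone C5=C6 bond then closes by thermal disrotatory 6π electrocyclisation, forming the C8–C8a bond between the ketene carbon and pyranone C6 and closing ring A as the six-membered dienone 15, which aromatises by enolisation of C8a–H toward the C8 carbonyl. This is the Moore rearrangement of 4-aryl-, 4-heteroaryl- and 4-alkenyl-4-hydroxycyclobutenones to hydroquinones, applied here to an alkene embedded in a 4-pyranone. The only new stereocentre (C8a of 15) is transient, so nothing needs control. The step needs outward rotation of the hydroxyl, secured by the torquoselectivity of donor substituents at C4, and C–C closure at C6 instead of acylation of the C4 carbonyl oxygen, secured because the oxygen closure would need a seven-membered ring while the six-membered pericyclic closure is made irreversible by aromatisation. Connectivity alone fixes the pattern (carbinol oxygen to 5-OH, squarate methoxyls to 6- and 7-OMe, ketene oxygen to 8-OH), and exclusion of air keeps the electron-rich hydroquinone from oxidising to the quinone.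

**Step 10**
Reactants: 16 4'-benzyloxy-5,8-dihydroxy-3,6,7-trimethoxyflavone
Product: 17 4'-benzyloxy-5-hydroxy-3,6,7,8-tetramethoxyflavone
Conditions: MeI (1.1 equiv), K2CO3, degassed acetone, 40 °C, Ar
Reagents that add atoms: iodomethane, CI
Why: site-selective Williamson methylation, because the 5-hydroxyl is tied up in a hydrogen bond to the C4 carbonyl and is a poor nucleophile, so one equivalent of iodomethane should alkylate only the free 8-phenoxide.

**Step 11**
Reactants: 17 4'-benzyloxy-5-hydroxy-3,6,7,8-tetramethoxyflavone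
Product: 18 calycopterin (5,4'-dihydroxy-3,6,7,8-tetramethoxyflavone)
Conditions: H2 (1 atm), 10% Pd/C, EtOAc/MeOH, rt
Reagents that add atoms: none
Why: catalytic hydrogenolysis of the benzyl aryl ether frees the 4'-phenol, and the conjugated C2=C3 bond of the flavone and the aryl methyl ethers are not expected to react at ambient pressure and temperature.

**Compound list**
1 | furfural | O=Cc1ccco1 | starting material
2 | 1-(benzyloxy)-4-bromobenzene | Brc1ccc(OCc2ccccc2)cc1 | starting material
3 | 4-(benzyloxy)phenylmagnesium bromide | Br[Mg]c1ccc(OCc2ccccc2)cc1 | intermediate (not isolated)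
4 | [4-(benzyloxy)phenyl](furan-2-yl)methanol, racemic | OC(c1ccco1)c1ccc(OCc2ccccc2)cc1 | intermediate
5 | 2-[4-(benzyloxy)phenyl]-6-hydroxy-2H-pyran-3(6H)-one, racemic anomer mixture | O=C1C=CC(O)OC1c1ccc(OCc2ccccc2)cc1 | intermediate
6 | 2-[4-(benzyloxy)phenyl]-6-methoxy-2H-pyran-3(6H)-one, racemic anomer mixture | O=C1C=CC(OC)OC1c1ccc(OCc2ccccc2)cc1 | intermediate
7 | 4-[4-(benzyloxy)phenyl]-2-methoxy-3,7-dioxabicyclo[4.1.0]heptan-5-one, racemic diastereomer mixture | O=C1C2OC2C(OC)OC1c1ccc(OCc2ccccc2)cc1 | intermediate
8 | 2-[4-(benzyloxy)phenyl]-3-hydroxy-4H-pyran-4-one | O=c1ccoc(-c2ccc(OCc3ccccc3)cc2)c1O | intermediate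
9 | 2-[4-(benzyloxy)phenyl]-3-methoxy-4H-pyran-4-one | COc1c(-c2ccc(OCc3ccccc3)cc2)occc1=O | intermediate
10 | 2-[4-(benzyloxy)phenyl]-5-iodo-3-methoxy-4H-pyran-4-one | COc1c(-c2ccc(OCc3ccccc3)cc2)occ(I)c1=O | intermediate
11 | dimethyl squarate (3,4-dimethoxycyclobut-3-ene-1,2-dione) | COC1=C(OC)C(=O)C1=O | starting material
12 | {6-[4-(benzyloxy)phenyl]-5-methoxy-4-oxo-4H-pyran-3-yl}magnesium chloride | COc1c(-c2ccc(OCc3ccccc3)cc2)occ([Mg]Cl)c1=O | intermediate (not isolated)
13 | 4-{6-[4-(benzyloxy)phenyl]-5-methoxy-4-oxo-4H-pyran-3-yl}-4-hydroxy-2,3-dimethoxycyclobut-2-en-1-one, racemic | COC1=C(OC)C(O)(c2coc(-c3ccc(OCc4ccccc4)cc3)c(OC)c2=O)C1=O | intermediate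
14 | (Z)-4-{6-[4-(benzyloxy)phenyl]-5-methoxy-4-oxo-4H-pyran-3-yl}-4-hydroxy-2,3-dimethoxybuta-1,3-dien-1-one (dienylketene) | COC(=C=O)/C(OC)=C(/O)c1coc(-c2ccc(OCc3ccccc3)cc2)c(OC)c1=O | intermediate (not isolated)
15 | 2-[4-(benzyloxy)phenyl]-5-hydroxy-3,6,7-trimethoxy-8aH-chromene-4,8-dione, racemic | COC1=C(OC)C(=O)C2OC(c3ccc(OCc4ccccc4)cc3)=C(OC)C(=O)C2=C1O | intermediate (not isolated)
16 | 4'-benzyloxy-5,8-dihydroxy-3,6,7-trimethoxyflavone | COc1c(OC)c(O)c2c(=O)c(OC)c(-c3ccc(OCc4ccccc4)cc3)oc2c1O | intermediate
17 | 4'-benzyloxy-5-hydroxy-3,6,7,8-tetramethoxyflavone | COc1c(OC)c(O)c2c(=O)c(OC)c(-c3ccc(OCc4ccccc4)cc3)oc2c1OC | intermediate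
18 | calycopterin | COc1c(OC)c(O)c2c(=O)c(OC)c(-c3ccc(O)cc3)oc2c1OC | target

**Totals**
Total step count: 11. Longest linear sequence: 11 steps (from 1 and 2 to 18; dimethyl squarate 11 is bought).

**Steps most likely to fail**

1. Step 9. The ketene may be intercepted by the free tertiary hydroxyl (lactonisation) in competition with closure onto the partly aromatic pyranone, and the electron-rich hydroquinone may be lost by oxidation during thermolysis and isolation. The fallback sets out from 13 and comes back at 17. The carbinol of 13 is silylated (TBSOTf, 2,6-lutidine, CH2Cl2, −78 to 0 °C) to 4-(tert-butyldimethylsilyloxy)-4-{6-[4-(benzyloxy)phenyl]-5-methoxy-4-oxo-4H-pyran-3-yl}-2,3-dimethoxycyclobut-2-en-1-one F1, which can no longer lactonise. Thermolysis in degassed toluene should then give the mono-protected hydroquinone 4'-benzyloxy-5-(tert-butyldimethylsilyloxy)-8-hydroxy-3,6,7-trimethoxyflavone F2, which is less prone to oxidation. Its only free hydroxyl is methylated (MeI, K2CO3, acetone) to 4'-benzyloxy-5-(tert-butyldimethylsilyloxy)-3,6,7,8-tetramethoxyflavone F3, and Bu4NF in THF removes the silyl group to give 17.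

2. Step 8. The metallated pyranone may fragment by β-elimination of the ring oxygen (ring opening to an ynone enolate), the exchange reagent may attack the pyranone, or a second addition to the squarate may occur. The fallback sets out from 10 and comes back at 13. Zinc dust inserts directly into the C–I bond (Zn, LiCl, THF, 25–40 °C) to give the thermally robust, non-basic {6-[4-(benzyloxy)phenyl]-5-methoxy-4-oxo-4H-pyran-3-yl}zinc iodide F4. Its addition to the strained ketone carbonyl of 11 is promoted by MgCl2 in THF, and aqueous NH4Cl work-up gives 13.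

3. Step 7. Site selectivity may be poor, with iodination of the benzyloxyphenyl ring ortho to oxygen or double iodination competing with attack at C5. The fallback sets out from 9 and comes back at 10. Carbonyl-directed C–H zincation with TMP2Zn·2MgCl2·2LiCl (THF, −30 °C), in which magnesium bound to the C4 carbonyl should steer the amide base to the neighbouring C5–H, gives {6-[4-(benzyloxy)phenyl]-5-methoxy-4-oxo-4H-pyran-3-yl}zinc chloride F5 (written as the monomeric zinc chloride). Quenching with I2 gives 10 without any electrophilic attack on the arene.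

**Further compounds**
F1 | step 9 | 4-(tert-butyldimethylsilyloxy)-4-{6-[4-(benzyloxy)phenyl]-5-methoxy-4-oxo-4H-pyran-3-yl}-2,3-dimethoxycyclobut-2-en-1-one, racemic | COC1=C(OC)C(O[Si](C)(C)C(C)(C)C)(c2coc(-c3ccc(OCc4ccccc4)cc3)c(OC)c2=O)C1=O
F2 | step 9 | 4'-benzyloxy-5-(tert-butyldimethylsilyloxy)-8-hydroxy-3,6,7-trimethoxyflavone | COc1c(OC)c(O[Si](C)(C)C(C)(C)C)c2c(=O)c(OC)c(-c3ccc(OCc4ccccc4)cc3)oc2c1O
F3 | step 9 | 4'-benzyloxy-5-(tert-butyldimethylsilyloxy)-3,6,7,8-tetramethoxyflavone | COc1c(OC)c(O[Si](C)(C)C(C)(C)C)c2c(=O)c(OC)c(-c3ccc(OCc4ccccc4)cc3)oc2c1OC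
F4 | step 8 | {6-[4-(benzyloxy)phenyl]-5-methoxy-4-oxo-4H-pyran-3-yl}zinc iodide | COc1c(-c2ccc(OCc3ccccc3)cc2)occ([Zn]I)c1=O
F5 | step 7 | {6-[4-(benzyloxy)phenyl]-5-methoxy-4-oxo-4H-pyran-3-yl}zinc chloride | COc1c(-c2ccc(OCc3ccccc3)cc2)occ([Zn]Cl)c1=O
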